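The plan disconnects the cis-fused γ-butyrolactone from the cycloheptane at the ring-fusion bond C6–C7 and at C11–C12, the bond between the lactone α-carbon and its carbonyl (xanthanolide numbering). A single intramolecular hetero-Pauson–Khand cyclocarbonylation of an allenyl aldehyde makes both bonds and the O–C12 bond, closing the seven-membered carbocycle and the lactone together and setting C6 and C7. It exploits the vicinal pairing of the C6 oxygen with the C7 branch that carries C11–C13. The precursor is an acyclic α-alkoxy aldehyde carrying all other stereocentres (C1, C5, C9, C10), the crotonyl ketone and a terminal allene, assembled from L-erythronolactone acetonide.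

Key step: step 9

Numbering used: ring carbons C1 (tertiary carbinol), C5 (angelate-bearing), C6 (lactone O–CH), C7 (fusion CH), C8 (CH2), C9 (carbinol), C10 (CHMe); C11 lactone α-carbon, C12 lactone carbonyl, C13 its methyl; C2–C4 and C15 the crotonyl chain.

Assumption: 2,3-O-isopropylidene-L-erythronolactone, the enantiomer of the lactone made from erythorbic acid, is taken as a purchasable chiral-pool compound.

Step 1
Reactants: 1 (S)-but-3-en-2-ol
Product: 2 (S)-but-3-en-2-yl methyl carbonate
Conditions: ClCO2Me, pyridine, CH2Cl2, 0 °C
Reagents that add atoms: methyl chloroformate, COC(=O)Cl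
Why: Carbonate formation by O-acylation of the secondary alcohol with the chloroformate should be clean and leaves the carbinol stereocentre untouched.

Step 2
Reactants: 3 2,3-O-isopropylidene-L-erythronolactone; 2 (S)-but-3-en-2-yl methyl carbonate
Product: 5 2-C-[(S)-but-3-en-2-yl]-2,3-O-isopropylidene-L-erythronolactone, via lithium enolate 4 (not isolated)
Conditions: LiN(i-Pr)2, THF, −78 °C; then 2, RhCl(PPh3)3 (10 mol %), P(OMe)3 (40 mol %), −78 to −20 °C
Reagents that add atoms: none
Why: Rhodium-catalysed stereospecific allylic alkylation (a Tsuji–Trost-type substitution through a configurationally stable rhodium allyl) should join the lithium enolate to the carbon that bore the carbonate with net retention, so that C10 (S) is copied from 1, while C1 is fixed because the electrophile can only reach the convex face of the cis-fused dioxolane–lactone bicycle, whose ring fusion also disfavours β-elimination of the acetonide oxygen at low temperature.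

Step 3
Reactants: 5 2-C-[(S)-but-3-en-2-yl]-2,3-O-isopropylidene-L-erythronolactone
Product: 7 2-C-[(R)-1-oxopropan-2-yl]-2,3-O-isopropylidene-L-erythronolactone, via ozonide 6 (not isolated)
Conditions: O3, CH2Cl2, −78 °C; then PPh3, −78 °C to rt
Reagents that add atoms: ozone, [O-][O+]=O
Why: Ozonolysis of the terminal vinyl group with reductive work-up should give the α-methyl aldehyde (C9) without epimerising C10, since no base is present and the lactone and acetonide are inert to ozone.

Step 4
Reactants: 7 2-C-[(R)-1-oxopropan-2-yl]-2,3-O-isopropylidene-L-erythronolactone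
Product: 9 2-C-[(2S,3R)-3-hydroxyhex-5-yn-2-yl]-2,3-O-isopropylidene-L-erythronolactone, via boronate ester 8 (not isolated)
Conditions: allenylboronic acid pinacol ester, (R)-TRIP phosphoric acid (10 mol %), 4 Å MS, toluene, 0 °C; aqueous work-up
Reagents that add atoms: allenylboronic acid pinacol ester, C=C=CB1OC(C)(C)C(C)(C)O1
Why: Chiral-phosphoric-acid-catalysed propargylation by the allenylboronate (allenylboration through a closed six-membered SE2' transition state) should add the propargyl group to the Re face of the aldehyde, the catalyst sense being reinforced by the Felkin–Anh preference imposed by the quaternary C1 as the large α-substituent, which sets C9 (R, syn to the C10 methyl); the oxygen stays masked as boronate 8 until work-up, so it cannot attack the lactone.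

Step 5
Reactants: 9 2-C-[(2S,3R)-3-hydroxyhex-5-yn-2-yl]-2,3-O-isopropylidene-L-erythronolactone
Product: 10 2-C-[(2S,3R)-3-(tert-butyldimethylsilyloxy)hex-5-yn-2-yl]-2,3-O-isopropylidene-L-erythronolactone
Conditions: TBSOTf, 2,6-lutidine, CH2Cl2, −78 to 0 °C
Reagents that add atoms: tert-butyldimethylsilyl triflate, CC(C)(C)[Si](C)(C)OS(=O)(=O)C(F)(F)F
Why: Silylation of the hindered secondary alcohol with the silyl triflate should be fast and mild enough to leave the lactone and the α-stereocentres alone, and it blocks the C9 hydroxyl against lactol formation with the later C6 aldehyde.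

Step 6
Reactants: 10 2-C-[(2S,3R)-3-(tert-butyldimethylsilyloxy)hex-5-yn-2-yl]-2,3-O-isopropylidene-L-erythronolactone
Product: 12 2-C-[(2S,3R)-3-(tert-butyldimethylsilyloxy)hepta-5,6-dien-2-yl]-2,3-O-isopropylidene-L-erythronolactone, via propargylic amine 11 (not isolated)
Conditions: (CH2O)n, CuBr (30 mol %), i-Pr2NH, 1,4-dioxane, reflux
Reagents that add atoms: paraformaldehyde (formaldehyde unit), C=O
Why: Crabbé homologation should convert the terminal alkyne into the terminal allene by copper-mediated Mannich condensation to amine 11 followed by intramolecular hydride transfer and loss of the imine, adding C13 without creating any stereo element.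

Step 7
Reactants: 12 2-C-[(2S,3R)-3-(tert-butyldimethylsilyloxy)hepta-5,6-dien-2-yl]-2,3-O-isopropylidene-L-erythronolactone; 13 (E)-1-bromoprop-1-ene
Product: 15 cyclic hemiketal of the C2 (E)-prop-1-enyl ketone with the C6 hydroxyl (anomer mixture), via (E)-prop-1-enyllithium 14 (not isolated)
Conditions: 13, t-BuLi (2 equiv), Et2O, −78 °C; then 12, THF, −78 °C; AcOH quench at −78 °C
Reagents that add atoms: none
Why: Addition of the alkenyllithium (made with retention of the E geometry by bromine–lithium exchange) to the lactone carbonyl should stop at the ketone oxidation level because the tetrahedral lithium alkoxide is stable at −78 °C and is protonated to the cyclic hemiketal, whose configuration at C2 is irrelevant.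

Step 8
Reactants: 15 cyclic hemiketal (anomer mixture)
Product: 16 (4R,5S)-5-[(E)-but-2-enoyl]-5-[(2S,3R)-3-(tert-butyldimethylsilyloxy)hepta-5,6-dien-2-yl]-2,2-dimethyl-1,3-dioxolane-4-carbaldehyde
Conditions: Dess–Martin periodinane, pyridine, CH2Cl2, 0 °C to rt
Reagents that add atoms: none
Why: Dess–Martin oxidation should act on the primary C6 hydroxyl of the open hydroxy-enone tautomer, which is in ring–chain equilibrium with the hemiketal and is the only oxidisable alcohol (the hemiketal hydroxyl is tertiary), draining the equilibrium to the keto-aldehyde without base that could epimerise C5.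

Step 9
Reactants: 16 keto-aldehyde (C6 aldehyde, C1/C5 acetonide, C2 crotonyl ketone, C9 silyl ether, terminal allene)
Product: 17 (1S,5S,6R,7S,9R,10S)-tricyclic α-methylene-γ-butyrolactone (C11=C13 exocyclic; 1,5-O-isopropylidene; 9-O-TBS; crotonyl at C1)
Conditions: Mo(CO)6 (1.2 equiv), DMSO (10 equiv), toluene, 100 °C, 0.01 M
Reagents that add atoms: molybdenum hexacarbonyl (CO source), [Mo].[C-]#[O+].[C-]#[O+].[C-]#[O+].[C-]#[O+].[C-]#[O+].[C-]#[O+]
Why: Zerovalent molybdenum, freed of CO by DMSO, should bind the C6 aldehyde and the proximal C7=C11 bond of the allene and couple them oxidatively to an oxamolybdacyclopentane (C6–C7 bond), after which CO inserts into the Mo–C11 alkenyl bond (C11–C12 bond) and C–O reductive elimination releases the lactone; this is an intramolecular hetero-Pauson–Khand [2+2+1] cyclocarbonylation, the closest known case being the same reaction of allenyl aldehydes to cis-fused bicyclic α-methylene-γ-butyrolactones with five- and six-membered carbocycles. The cycloheptane closes by bonding of C7 to the metal-bound aldehyde carbon (seven-membered closure, exo with respect to the proximal π bond) and the butyrolactone closes by the carbonylative O–C12 reductive elimination, the chain being pre-folded by its substituents at C1, C5, C9 and C10 and by the trans-dioxolane. C6 and C7 are created together, and their cis relationship should follow from the suprafacial metallacycle. The configuration of C6 relative to C5 should follow from a dipole-minimised conformer in which the C6=O bond is antiperiplanar to the C5–O bond of the dioxolane while the tether can reach only the carbonyl face syn-clinal to C1, which places the new C6–O bond trans to C5–O. The step needs chemoselectivity for the aldehyde over the C2 ketone, which the much easier η2-binding of an aldehyde and the quaternary C1 next to the conjugated ketone should secure, and regioselectivity for the proximal allene π bond, secured because the distal bond would demand an eight-membered ring. C11 is left as an exocyclic methylene and is set in step 10.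

Step 10
Reactants: 17 tricyclic α-methylene-γ-butyrolactone
Product: 18 (1S,5S,6R,7S,9R,10S,11R)-tricyclic α-methyl-γ-butyrolactone (1,5-O-isopropylidene; 9-O-TBS)
Conditions: H2 (1 atm), RhCl(PPh3)3 (10 mol %), toluene, rt
Reagents that add atoms: none
Why: Homogeneous hydrogenation with RhCl(PPh3)3 should reduce the unhindered 1,1-disubstituted exocyclic methylene much faster than the trans-disubstituted conjugated enone, and delivery of hydrogen to the convex face of the cis-fused lactone (the face of H6 and H7) places the new methyl on the concave face, which sets C11 (R).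

Step 11
Reactants: 18 tricyclic α-methyl-γ-butyrolactone acetonide
Product: 19 C1,C5-diol (9-O-TBS; des-angeloyl target skeleton)
Conditions: AcOH/H2O (4:1), 40 °C
Reagents that add atoms: none
Why: Acid-catalysed acetal hydrolysis should cleave the strained trans-fused dioxolane selectively, the hindered secondary silyl ether, the lactone and the enone being stable to aqueous acetic acid.

Step 12
Reactants: 19 C1,C5-diol (9-O-TBS); 20 angelic acid
Product: 22 9-O-TBS ether of the target (C5 angelate), via mixed anhydride 21 (not isolated)
Conditions: 20, 2,4,6-trichlorobenzoyl chloride, Et3N, toluene, rt; then 19, 80 °C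
Reagents that add atoms: none
Why: Yamaguchi esterification through anhydride 21 should acylate the secondary C5 hydroxyl and not the tertiary C1 hydroxyl, and the DMAP-free conditions are those under which the Z-configured angelate is transferred without isomerisation to the tiglate.

Step 13
Reactants: 22 9-O-TBS ether of the target
Product: 23 target (CNP0183494.1)
Conditions: HF·pyridine, pyridine, THF, 0 °C to rt
Reagents that add atoms: none
Why: Desilylation with buffered HF·pyridine should free the C9 hydroxyl without touching the angelate, the lactone, the enone or the tertiary α-hydroxy ketone.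

Compound list
1 | (S)-but-3-en-2-ol | C[C@H](O)C=C | starting material
2 | (S)-but-3-en-2-yl methyl carbonate | C[C@H](OC(=O)OC)C=C | intermediate
3 | 2,3-O-isopropylidene-L-erythronolactone | CC1(C)O[C@H]2COC(=O)[C@H]2O1 | starting material
4 | lithium enolate of 3 | [Li]OC1=C2OC(C)(C)O[C@H]2CO1 | intermediate
5 | 2-C-[(S)-but-3-en-2-yl]-2,3-O-isopropylidene-L-erythronolactone | O=C1OC[C@@H]2OC(C)(C)O[C@]12[C@@H](C)C=C | intermediate
6 | secondary ozonide of 5 (1,2,4-trioxolane at C9) | O=C1OC[C@@H]2OC(C)(C)O[C@]12[C@@H](C)C1OCOO1 | intermediate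
7 | 2-C-[(R)-1-oxopropan-2-yl]-2,3-O-isopropylidene-L-erythronolactone | O=C1OC[C@@H]2OC(C)(C)O[C@]12[C@@H](C)C=O | intermediate
8 | pinacol boronate ester of alcohol 9 | O=C1OC[C@@H]2OC(C)(C)O[C@]12[C@@H](C)[C@H](OB1OC(C)(C)C(C)(C)O1)CC#C | intermediate
9 | 2-C-[(2S,3R)-3-hydroxyhex-5-yn-2-yl]-2,3-O-isopropylidene-L-erythronolactone | O=C1OC[C@@H]2OC(C)(C)O[C@]12[C@@H](C)[C@H](O)CC#C | intermediate
10 | 2-C-[(2S,3R)-3-(tert-butyldimethylsilyloxy)hex-5-yn-2-yl]-2,3-O-isopropylidene-L-erythronolactone | O=C1OC[C@@H]2OC(C)(C)O[C@]12[C@@H](C)[C@H](O[Si](C)(C)C(C)(C)C)CC#C | intermediate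
11 | N,N-diisopropyl propargylic amine (Mannich base of 10) | O=C1OC[C@@H]2OC(C)(C)O[C@]12[C@@H](C)[C@H](O[Si](C)(C)C(C)(C)C)CC#CCN(C(C)C)C(C)C | intermediate
12 | 2-C-[(2S,3R)-3-(tert-butyldimethylsilyloxy)hepta-5,6-dien-2-yl]-2,3-O-isopropylidene-L-erythronolactone | O=C1OC[C@@H]2OC(C)(C)O[C@]12[C@@H](C)[C@H](O[Si](C)(C)C(C)(C)C)CC=C=C | intermediate
13 | (E)-1-bromoprop-1-ene | C/C=C/Br | starting material
14 | (E)-prop-1-enyllithium | C/C=C/[Li] | intermediate
15 | cyclic hemiketal of the C2 (E)-prop-1-enyl ketone with the C6 hydroxyl (anomer mixture) | C/C=C/C1(O)OC[C@@H]2OC(C)(C)O[C@]12[C@@H](C)[C@H](O[Si](C)(C)C(C)(C)C)CC=C=C | intermediate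
16 | (4R,5S)-5-[(E)-but-2-enoyl]-5-[(2S,3R)-3-(tert-butyldimethylsilyloxy)hepta-5,6-dien-2-yl]-2,2-dimethyl-1,3-dioxolane-4-carbaldehyde | O=C[C@@H]1OC(C)(C)O[C@@]1(C(=O)/C=C/C)[C@@H](C)[C@H](O[Si](C)(C)C(C)(C)C)CC=C=C | intermediate
17 | (1S,5S,6R,7S,9R,10S)-tricyclic α-methylene-γ-butyrolactone (1,5-O-isopropylidene; 9-O-TBS) | CC1(C)O[C@H]2[C@@H]3OC(=O)C(=C)[C@@H]3C[C@@H](O[Si](C)(C)C(C)(C)C)[C@H](C)[C@@]2(O1)C(=O)/C=C/C | intermediate
18 | (1S,5S,6R,7S,9R,10S,11R)-tricyclic α-methyl-γ-butyrolactone (1,5-O-isopropylidene; 9-O-TBS) | CC1(C)O[C@H]2[C@@H]3OC(=O)[C@H](C)[C@@H]3C[C@@H](O[Si](C)(C)C(C)(C)C)[C@H](C)[C@@]2(O1)C(=O)/C=C/C | intermediate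
19 | C1,C5-diol (9-O-TBS; des-angeloyl target) | O[C@H]1[C@@H]2OC(=O)[C@H](C)[C@@H]2C[C@@H](O[Si](C)(C)C(C)(C)C)[C@H](C)[C@@]1(O)C(=O)/C=C/C | intermediate
20 | angelic acid, (Z)-2-methylbut-2-enoic acid | C/C=C(/C)C(=O)O | starting material
21 | angelic 2,4,6-trichlorobenzoic mixed anhydride | C/C=C(/C)C(=O)OC(=O)c1c(Cl)cc(Cl)cc1Cl | intermediate
22 | 9-O-TBS ether of the target | C/C=C(/C)C(=O)O[C@H]1[C@@H]2OC(=O)[C@H](C)[C@@H]2C[C@@H](O[Si](C)(C)C(C)(C)C)[C@H](C)[C@@]1(O)C(=O)/C=C/C | intermediate
23 | CNP0183494.1 (1S,5S,6R,7S,9R,10S,11R) | C/C=C(/C)C(=O)O[C@H]1[C@@H]2OC(=O)[C@H](C)[C@@H]2C[C@@H](O)[C@H](C)[C@@]1(O)C(=O)/C=C/C | target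

Total step count: 13
Longest linear sequence: 13 steps (from 1; 12 steps from lactone 3)

Steps most likely to fail

Step 9. The seven-membered closure may be slow, which would let the zerovalent molybdenum engage the conjugated C2 ketone instead (six-membered closure or unproductive enone binding), or allow allene oligomerisation and erosion of facial selectivity at C6. The fallback removes the competing carbonyl before the same cyclocarbonylation. It sets out from hemiketal 15: Luche reduction (NaBH4, CeCl3·7H2O, MeOH) of the open enone tautomer should give the diol F1. Silylation of both hydroxyls (Et3SiOTf, 2,6-lutidine) gives the bis(triethylsilyl) ether F2. Swern oxidation converts the primary silyl ether directly into the aldehyde F3. Mo(CO)6/DMSO then gives the α-methylene lactone F4, and hydrogenation over RhCl(PPh3)3 gives the α-methyl lactone F5, now with no enone to compete. AcOH/H2O removes acetonide and triethylsilyl group together to give the triol F6, and MnO2 oxidises only the allylic C2 alcohol. The route is rejoined at diol 19.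

Step 2. The lithium enolate may β-eliminate the acetonide oxygen on warming, the tetrasubstituted enolate may attack the hindered secondary allyl terminus too slowly, or substitution may leak to the linear crotyl product with loss of stereospecificity. The fallback replaces stereospecific substitution by catalyst-controlled allylation of a neutral nucleophile. From lactone 3, LiN(i-Pr)2 and Me3SiCl at −78 °C should give the trimethylsilyl ketene acetal F7. This is allylated with achiral (E)-but-2-enyl methyl carbonate under [Ir(cod)Cl]2 and a binaphthol-derived bis(1-phenylethyl)amine phosphoramidite (the ligand enantiomer that leads to the 10S branched product), with ZnF2/CsF as silyl acceptor. The branched-selective iridium allyl substitution sets C10 by the catalyst and C1 by the convex face of the bicycle. The route is rejoined at alkene 5.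

Step 12. Acylation of the hindered C5 hydroxyl may be slow, during which the angelate may isomerise to the tiglate or the mixed anhydride may transfer its trichlorobenzoyl group. The fallback builds the Z-alkene after acylation. From diol 19, esterification with 2-[bis(2,2,2-trifluoroethoxy)phosphoryl]propanoic acid (DCC, catalytic DMAP) should give the phosphonate ester F8. Still–Gennari olefination with acetaldehyde (KN(SiMe3)2, 18-crown-6, THF, −78 °C) then forms the Z-trisubstituted alkene. The route is rejoined at angelate 22.

Further compounds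
F1 | step 9 | C2,C6-diol from Luche reduction of 15 (C2 epimers) | OC[C@@H]1OC(C)(C)O[C@@]1(C(O)/C=C/C)[C@@H](C)[C@H](O[Si](C)(C)C(C)(C)C)CC=C=C
F2 | step 9 | C2,C6-bis(triethylsilyl) ether | CC[Si](CC)(CC)OC[C@@H]1OC(C)(C)O[C@@]1(C(O[Si](CC)(CC)CC)/C=C/C)[C@@H](C)[C@H](O[Si](C)(C)C(C)(C)C)CC=C=C
F3 | step 9 | C6 aldehyde with C2 triethylsilyl ether | O=C[C@@H]1OC(C)(C)O[C@@]1(C(O[Si](CC)(CC)CC)/C=C/C)[C@@H](C)[C@H](O[Si](C)(C)C(C)(C)C)CC=C=C
F4 | step 9 | tricyclic α-methylene lactone with C2 triethylsilyl ether | CC1(C)O[C@H]2[C@@H]3OC(=O)C(=C)[C@@H]3C[C@@H](O[Si](C)(C)C(C)(C)C)[C@H](C)[C@@]2(O1)C(O[Si](CC)(CC)CC)/C=C/C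
F5 | step 9 | tricyclic α-methyl lactone with C2 triethylsilyl ether | CC1(C)O[C@H]2[C@@H]3OC(=O)[C@H](C)[C@@H]3C[C@@H](O[Si](C)(C)C(C)(C)C)[C@H](C)[C@@]2(O1)C(O[Si](CC)(CC)CC)/C=C/C
F6 | step 9 | C1,C2,C5-triol (9-O-TBS) | O[C@H]1[C@@H]2OC(=O)[C@H](C)[C@@H]2C[C@@H](O[Si](C)(C)C(C)(C)C)[C@H](C)[C@@]1(O)C(O)/C=C/C
F7 | step 2 | trimethylsilyl ketene acetal of 3 | C[Si](C)(C)OC1=C2OC(C)(C)O[C@H]2CO1
F8 | step 12 | C5 2-[bis(2,2,2-trifluoroethoxy)phosphoryl]propanoate of 19 | CC(C(=O)O[C@H]1[C@@H]2OC(=O)[C@H](C)[C@@H]2C[C@@H](O[Si](C)(C)C(C)(C)C)[C@H](C)[C@@]1(O)C(=O)/C=C/C)P(=O)(OCC(F)(F)F)OCC(F)(F)F
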